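## Structural features

The target is a heterodimer in which a 2,2-dimethyl-2H-chromene (pyran ring O1, C2, C3, C4, C4a, C8a fused to a fully substituted benzene ring C4a, C5, C6, C7, C8, C8a) is joined through one methylene carbon at C6 to C3 of a 6-ethyl-4-hydroxy-5-methyl-2H-pyran-2-one. The benzene ring is a phloroglucinol whose three oxygens are O1 (on C8a) and the free hydroxyls on C5 and C7. C8, between the C7 hydroxyl and O1, carries the (2S)-2-methylbutanoyl group, and C6, between the two hydroxyls, carries the bridge. The only stereocentre is the α-carbon of the acyl chain, which has no neighbouring stereocentre but sits next to an aryl ketone and can be lost by enolisation under acid, base or Lewis acid. Other fragile elements are the electron-rich, styrene-like C3=C4 alkene (acid-sensitive), the methylene bridge between two vinylogous acids (open to retro-Michael exchange) and the acidic hydroxypyrone lactone. The real difficulty is regiochemical, because C6 and C8 are both nucleophilic and the acyl group and the bridge must be placed without ambiguity and without eroding the stereocentre. The key step uses the fact that O1, the quaternary C2 with its two methyl groups and the cis C3=C4 alkene of the pyran ring correspond to the ring oxygen, the lactone carbonyl carbon and the alkene of a coumarin, so that two methyl additions at that carbonyl give the gem-dimethyl carbinol on a Z alkene that is already attached to the correct phenol oxygen.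

## Logic of the disconnections

26 ⇒ 19 + 24. The bond between the bridging methylene carbon and pyrone C3 is cut first. A methylene between a phenol ring and the α-carbon of a cyclic 1,3-dicarbonyl unit is the retron of a Michael addition to an ortho-quinone methide, so this cut splits the target into its two ring systems in one operation that needs neither Lewis acid nor metal. The forward step must release 25 from 19 and have it captured only by C3 of 24. Because 19 has no unsubstituted aryl position, self-alkylation of the arene is excluded by structure.

19 ⇒ 18. The two phenolic O–H bonds are traced back to acetal ethers. These ethers are not a detour: they let the lactone of 5 meet 6, and afterwards they direct both aryl metalations, so that no Friedel–Crafts acylation is needed on the chromene. The forward cleavage must be acidic enough for the acetals yet spare the C3=C4 alkene and the α-stereocentre.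

18 ⇒ 12 + 15, and 15 ⇒ 13. The C8–carbonyl bond is cut to the aryl anion 16 (from 12) and an acyl donor, 15, that already holds the S centre. C8–H is the last aryl hydrogen and lies between two oxygens, so its removal is unambiguous, and the stereocentre is introduced at low temperature. The demand is that addition to the amide carbonyl outruns proton abstraction from its α-carbon. 15 is one amide-forming step from 13.

12 ⇒ 9 + 10. The C6–CH2 bond is cut to the aryl anion 11 and the iminium carbon of 10. C6 lies between two acetal ethers and is the kinetically most acidic site of 9. The one-carbon unit enters as a tertiary amine that is inert to the second metalation and later serves as the leaving group. The demand is that the first metalation selects C6 over C8.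

9 ⇒ 8. The O1–C2 ether bond is cut. The tertiary allylic alcohol of 8 ionises easily and the Z alkene holds the phenol oxygen within reach, so a six-membered ether closes under very mild acid. The demand is that the acid leaves the acetal ethers alone.

8 ⇒ 5 + 6. Both C2–CH3 bonds are cut, which turns the carbinol carbon into a lactone carbonyl and the open chain into a ring; two equivalents of 6 are therefore built in. This removes the quaternary carbon and fixes the alkene geometry and the ring fusion in a simple bicyclic precursor. The forward step needs two 1,2-additions and no 1,4-addition.

5 ⇒ 2 + 3, and 2 ⇒ 1. The C3=C4 alkene and the lactone O–C(=O) bond are cut to an ortho-hydroxy aldehyde and a stabilised ylide. The phenol beside the aldehyde becomes O1, so the fusion is defined from the first step. 2 comes from 1 by etherification of the two phenols that are not tied up in the hydrogen bond to the aldehyde.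

24 ⇒ 21 + 22, and 21 ⇒ 20. The pyrone C4–C5 and O1–C2 bonds are cut to a silyl enol ether and a malonyl unit. 20 supplies C5, C6, both alkyl groups and the ring oxygen. The forward step needs C-acylation before O-acylation.

## Other disconnections considered

Alternative 1: The cut goes through the benzene ring itself. C8–C8a and C6–C7 are formed when diene A1 adds to the chiral ynone A2, and loss of one alkoxy group and of the silyl group aromatises the cycloadduct to ketone A3.
- In favour: the acyl group and its stereocentre are part of the ring from the moment the ring exists, so neither a metalation nor an electrophilic acylation is needed to place it, and A3 has three chemically different oxygens. On the placement of the acyl group this plan is the better of the two.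
- Against: A2 holds its stereocentre between a ketone and an electron-poor alkyne, a more acidic position than in any intermediate of the chosen route, and it must survive a thermal cycloaddition and an elimination.
- Against: A3 has none of the pyran carbons and no bridge. The oxygen that must become O1 is a methyl ether ortho to the ketone, and chelation-assisted ether cleavage should free the ortho ethyl ether as well, giving the symmetrical triol A4. The differentiation is then spent, and a pyran-forming condensation could close on either side of the acyl group.
- Comparison: structurally, the chosen plan takes O1, C2 and the C3=C4 alkene from one lactone with the fusion fixed, whereas this alternative fixes the acyl group and leaves the pyran ring open. Mechanistically, a pericyclic ring construction stands against two polar carbonyl additions, and both are sound in principle. In step economy the alternative is longer, since A2 needs its own preparation and all chromene and bridge chemistry still follows A3.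

Alternative 2: The cut is the pyrone C3–C4 bond. In the forward sense the ester enolate of enol ester A5 attacks the neighbouring cis methyl ester (Dieckmann closure) and gives the hydroxypyrone A6.
- In favour: the bridge carbon is an ordinary chain carbon of a propanoate, in place before the pyrone exists, so no quinone methide is involved and no exchange of partners across the methylene is possible. On robustness of the bridge this alternative is the better.
- Equal: A6 contains the chromene of 9, so the pyran ring could be made by the same lactone-to-pyran step.
- Against: A5 needs a three-carbon acid chain at C6 and a geometrically defined O-acylation of a β-keto ester enol (O- versus C-acylation, Z versus E). The enolate of an enol ester may also expel the enolate as a leaving group instead of cyclising.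
- Against, and most serious: A6 has no acyl group at C8. Once the hydroxypyrone is present, its acidic hydroxyl and the γ-protons of the 6-ethyl group block a directed metalation, so the acyl group would have to enter by Friedel–Crafts chemistry on the chromene, with hazard to alkene and stereocentre.
- Comparison: the structure passes through the same intermediate 9 and the same first metalation site. The mechanism is a carbanion cyclisation instead of a conjugate addition. The route is longer by the chain extension and the enol ester, and its end game is less secure.

Alternative 3: The cuts are pyrone C4–C5 and O1–C2. In the forward sense 20, soft-enolised with MgBr2·OEt2 and iPr2NEt, is acylated at carbon by the acylbenzotriazole A7, and lactonisation through the enol oxygen of the new ketone then closes the ring to A8.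
- Equal: it uses the same 20 and makes the same two pyrone bonds as steps 9 and 10 of the chosen route.
- Better: the aryl ring of A8 is symmetrical (two equivalent acetal ethers beside the bridge, the benzyl ether para to it). The pyran ring can then be fused in only one way and the last free position takes the acyl group. This solves the regiochemistry by symmetry, whereas the chosen plan rests on the order of two metalations.
- Against: A7 has a very acidic C–H between two carbonyls, which can quench the enolate or eliminate to an acylketene.
- Against: the pyran ring has to be built late, after benzyl ether removal, onto a molecule that already holds the hydroxypyrone, by a phenol–enal condensation or a propargyl ether rearrangement and not from a lactone. The C8 acylation meets the same obstacle as in alternative 2.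
- Comparison: structurally the bridge is fixed early and safely, but the pyran ring comes late and less defined. Mechanistically it is enolate C-acylation and lactonisation against the one-pot silyl enol ether process of step 10. Reaching A8 is comparable in length to reaching 19, but chromene formation, deprotection and acylation after A8 make the whole longer.

Key step: step 3

Remark on the chemistry: the first lithiation of 9 is assumed to occur at C6, between the two MOM ethers, by analogy with 1,3-bis(methoxymethoxy)arenes; the order of the two metalations rests on this and a fallback covers it.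

## Route

Step 1
Reactants: 1 2,4,6-trihydroxybenzaldehyde
Product: 2 2-hydroxy-4,6-bis(methoxymethoxy)benzaldehyde
Conditions: MOMCl (2.2 equiv), iPr2NEt, CH2Cl2, 0 °C to rt
Reagents that add atoms: chloromethyl methyl ether, COCCl
Why: Base-mediated O-alkylation (Williamson type): the 4-hydroxyl is the most acidic and one of the two equivalent ortho hydroxyls follows, while the last one is held in a hydrogen bond to the aldehyde and stays free for the lactonisation.

Step 2
Reactants: 2 2-hydroxy-4,6-bis(methoxymethoxy)benzaldehyde; 3 ethyl (triphenylphosphoranylidene)acetate
Product: 5 5,7-bis(methoxymethoxy)-2H-chromen-2-one, via E-cinnamate ester 4 (not isolated)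
Conditions: PhNEt2, reflux
Reagents that add atoms: none
Why: Wittig olefination with the stabilised ylide gives the E-cinnamate 4; at the temperature of refluxing N,N-diethylaniline the alkene isomerises and the free phenol closes the lactone with loss of ethanol, the standard Wittig–lactonisation route from salicylaldehydes to coumarins.

Step 3
Reactants: 5 5,7-bis(methoxymethoxy)-2H-chromen-2-one; 6 methylmagnesium bromide
Product: 8 2-[(Z)-3-hydroxy-3-methylbut-1-en-1-yl]-3,5-bis(methoxymethoxy)phenol, via Z-enone bromomagnesium phenolate 7 (not isolated)
Conditions: MeMgBr (4 equiv), THF, 0 °C to rt; then pH 7 phosphate buffer, 0 °C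
Reagents that add atoms: methylmagnesium bromide, C[Mg]Br
Why: Two equivalents of 6 are built into the product, one for each new C2–CH3 bond, and the remainder is a margin against enolisation. The first methyl group adds to the lactone carbonyl C2 and the tetrahedral magnesium alkoxide collapses by expelling the C8a phenoxide, which opens the pyranone to the Z-configured methyl enone 7. The second methyl group adds 1,2 to that ketone and the tertiary alkoxide is protonated in the buffered quench to give 8. The closest known reaction type is the double addition of methyl Grignard or methyllithium reagents to coumarins, which gives ring-opened Z-allylic tertiary carbinols as precursors of 2,2-dimethyl-2H-chromenes. No ring is closed and no stereocentre is formed here, since the lactone ring is opened, the six-membered ether is closed only in step 4, and the Z geometry of the C3=C4 alkene is inherited from the ring because no intermediate allows rotation about that bond. The step needs carbonyl (1,2) attack instead of conjugate (1,4) attack in both additions: the hard methyl nucleophile prefers the carbonyl, C4 is deactivated by the ortho and para alkoxy donors and shielded by the peri C5 MOM ether, and in 7 the ortho phenoxide lowers the electrophilicity of the β-carbon further. Enolisation of the methyl ketone in 7 is the other competing path and is countered by excess reagent at 0 °C, while the MOM acetals are inert to the Grignard reagent.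

Step 4
Reactants: 8 2-[(Z)-3-hydroxy-3-methylbut-1-en-1-yl]-3,5-bis(methoxymethoxy)phenol
Product: 9 5,7-bis(methoxymethoxy)-2,2-dimethyl-2H-chromene
Conditions: PPTS (cat.), CH2Cl2, rt
Reagents that add atoms: none
Why: Acid-catalysed cyclodehydration: the tertiary allylic alcohol ionises to an aryl-stabilised allyl cation that the cis-placed phenol oxygen captures at the dimethyl-bearing carbon, closing the six-membered ether. A pyridinium acid in an aprotic solvent should leave the MOM acetals intact.

Step 5
Reactants: 9 5,7-bis(methoxymethoxy)-2,2-dimethyl-2H-chromene; 10 N,N-dimethylmethyleneiminium iodide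
Product: 12 1-[5,7-bis(methoxymethoxy)-2,2-dimethyl-2H-chromen-6-yl]-N,N-dimethylmethanamine, via C6 aryllithium 11 (not isolated)
Conditions: n-BuLi (1.2 equiv), THF, 0 °C; then 10, −78 °C to rt
Reagents that add atoms: none
Why: Directed ortho-metalation: C6–H lies between two chelating MOM ethers, whereas C8–H has only one MOM ether and the hindered, weakly coordinating pyran oxygen beside it. The aryllithium then adds to the iminium salt, a Mannich-type aminomethylation of an organolithium.

Step 6
Reactants: 13 (S)-2-methylbutanoic acid
Product: 15 (S)-N-methoxy-N,2-dimethylbutanamide, via acyl imidazole 14 (not isolated)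
Conditions: CDI, CH2Cl2, rt; then MeNH(OMe)·HCl, rt
Reagents that add atoms: N,O-dimethylhydroxylamine hydrochloride, CNOC.Cl
Why: Amide formation through the acyl imidazole; this near-neutral activation does not enolise the α-carbon, so the S configuration bought with 13 is carried over unchanged.

Step 7
Reactants: 12 1-[5,7-bis(methoxymethoxy)-2,2-dimethyl-2H-chromen-6-yl]-N,N-dimethylmethanamine; 15 (S)-N-methoxy-N,2-dimethylbutanamide
Product: 18 (2S)-1-{6-[(dimethylamino)methyl]-5,7-bis(methoxymethoxy)-2,2-dimethyl-2H-chromen-8-yl}-2-methylbutan-1-one, via C8 aryllithium 16 (not isolated), via lithium hemiaminal adduct 17 (not isolated)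
Conditions: s-BuLi, TMEDA, THF, −78 to −40 °C; then 15, −78 to 0 °C; then pH 7 buffer, 0 °C
Reagents that add atoms: none
Why: Second directed ortho-metalation at the only remaining aryl C–H (between the C7 MOM ether and O1), followed by Weinreb ketone synthesis. The chelated adduct 17 keeps the carbonyl masked until the quench, so neither over-addition nor enolisation of the new ketone should occur, and the stereocentre comes unchanged from 15.

Step 8
Reactants: 18 (2S)-1-{6-[(dimethylamino)methyl]-5,7-bis(methoxymethoxy)-2,2-dimethyl-2H-chromen-8-yl}-2-methylbutan-1-one
Product: 19 (2S)-1-{6-[(dimethylamino)methyl]-5,7-dihydroxy-2,2-dimethyl-2H-chromen-8-yl}-2-methylbutan-1-one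
Conditions: HCl (2 M in MeOH), 40 °C; then aq. NaHCO3
Reagents that add atoms: none
Why: Acid-catalysed acetal exchange transfers both methoxymethyl groups to methanol. The Mannich base is held as its ammonium salt, which should not extrude the amine at this temperature, and dilute methanolic acid is a usual way to remove MOM ethers from 2,2-dimethylchromenes without touching the alkene or an α-branched aryl ketone.

Step 9
Reactants: 20 3-pentanone
Product: 21 (Z)-trimethyl(pent-2-en-3-yloxy)silane
Conditions: TMSCl, NaI, Et3N, MeCN, rt
Reagents that add atoms: chlorotrimethylsilane, C[Si](C)(C)Cl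
Why: Soft enolisation and O-silylation by iodotrimethylsilane formed in the flask, giving mainly the Z enol ether; the geometry has no consequence because both isomers lead to the same pyrone.

Step 10
Reactants: 21 (Z)-trimethyl(pent-2-en-3-yloxy)silane; 22 malonyl dichloride
Product: 24 6-ethyl-4-hydroxy-5-methyl-2H-pyran-2-one, via dioxoheptanoyl chloride 23 (not isolated)
Conditions: Et2O, −78 °C to rt
Reagents that add atoms: none
Why: C-acylation of the silyl enol ether by one acid chloride (pyrone C4–C5), then lactonisation of the enolised ketone oxygen onto the second acid chloride (O1–C2); this is the known synthesis of 4-hydroxy-2-pyrones from silyl enol ethers and malonyl dichloride.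

Step 11
Reactants: 19 (2S)-1-{6-[(dimethylamino)methyl]-5,7-dihydroxy-2,2-dimethyl-2H-chromen-8-yl}-2-methylbutan-1-one; 24 6-ethyl-4-hydroxy-5-methyl-2H-pyran-2-one
Product: 26 3-({5,7-dihydroxy-2,2-dimethyl-8-[(2S)-2-methylbutanoyl]-2H-chromen-6-yl}methyl)-6-ethyl-4-hydroxy-5-methyl-2H-pyran-2-one, via ortho-quinone methide 25 (not isolated)
Conditions: 24 (1.5 equiv), 1,4-dioxane, 90 °C
Reagents that add atoms: none
Why: Thermal loss of dimethylamine from the phenolic Mannich base gives the ortho-quinone methide 25, which is captured at its exocyclic carbon by the nucleophilic C3 of the hydroxypyrone (Michael addition, the known C-alkylation of cyclic 1,3-dicarbonyl compounds by Mannich-base-derived quinone methides). The arene of 19 has no free position, so only the cross-coupled product can form, and no Lewis acid or strong base reaches the stereocentre.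

## Compound list

1 | 2,4,6-trihydroxybenzaldehyde | O=Cc1c(O)cc(O)cc1O | starting material
2 | 2-hydroxy-4,6-bis(methoxymethoxy)benzaldehyde | O=Cc1c(O)cc(OCOC)cc1OCOC | intermediate
3 | ethyl (triphenylphosphoranylidene)acetate | CCOC(=O)C=P(c1ccccc1)(c1ccccc1)c1ccccc1 | starting material
4 | ethyl (E)-3-[2-hydroxy-4,6-bis(methoxymethoxy)phenyl]prop-2-enoate | CCOC(=O)/C=C/c1c(O)cc(OCOC)cc1OCOC | intermediate
5 | 5,7-bis(methoxymethoxy)-2H-chromen-2-one | O=c1ccc2c(OCOC)cc(OCOC)cc2o1 | intermediate
6 | methylmagnesium bromide | C[Mg]Br | starting material
7 | bromomagnesium 2-[(Z)-3-oxobut-1-en-1-yl]-3,5-bis(methoxymethoxy)phenolate | CC(=O)/C=C\c1c(O[Mg]Br)cc(OCOC)cc1OCOC | intermediate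
8 | 2-[(Z)-3-hydroxy-3-methylbut-1-en-1-yl]-3,5-bis(methoxymethoxy)phenol | CC(C)(O)/C=C\c1c(O)cc(OCOC)cc1OCOC | intermediate
9 | 5,7-bis(methoxymethoxy)-2,2-dimethyl-2H-chromene | CC1(C)C=Cc2c(OCOC)cc(OCOC)cc2O1 | intermediate
10 | N,N-dimethylmethyleneiminium iodide | C=[N+](C)C.[I-] | starting material
11 | [5,7-bis(methoxymethoxy)-2,2-dimethyl-2H-chromen-6-yl]lithium | CC1(C)C=Cc2c(OCOC)c([Li])c(OCOC)cc2O1 | intermediate
12 | 1-[5,7-bis(methoxymethoxy)-2,2-dimethyl-2H-chromen-6-yl]-N,N-dimethylmethanamine | CN(C)Cc1c(OCOC)cc2OC(C)(C)C=Cc2c1OCOC | intermediate
13 | (S)-2-methylbutanoic acid | OC(=O)[C@@H](C)CC | starting material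
14 | (S)-1-(1H-imidazol-1-yl)-2-methylbutan-1-one | O=C(n1ccnc1)[C@@H](C)CC | intermediate
15 | (S)-N-methoxy-N,2-dimethylbutanamide | CON(C)C(=O)[C@@H](C)CC | intermediate
16 | {6-[(dimethylamino)methyl]-5,7-bis(methoxymethoxy)-2,2-dimethyl-2H-chromen-8-yl}lithium | CN(C)Cc1c(OCOC)c([Li])c2OC(C)(C)C=Cc2c1OCOC | intermediate
17 | lithium (2S)-1-{6-[(dimethylamino)methyl]-5,7-bis(methoxymethoxy)-2,2-dimethyl-2H-chromen-8-yl}-1-[methoxy(methyl)amino]-2-methylbutan-1-olate (both C1 epimers) | [Li]OC(N(C)OC)(c1c(OCOC)c(CN(C)C)c(OCOC)c2C=CC(C)(C)Oc12)[C@@H](C)CC | intermediate
18 | (2S)-1-{6-[(dimethylamino)methyl]-5,7-bis(methoxymethoxy)-2,2-dimethyl-2H-chromen-8-yl}-2-methylbutan-1-one | O=C(c1c(OCOC)c(CN(C)C)c(OCOC)c2C=CC(C)(C)Oc12)[C@@H](C)CC | intermediate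
19 | (2S)-1-{6-[(dimethylamino)methyl]-5,7-dihydroxy-2,2-dimethyl-2H-chromen-8-yl}-2-methylbutan-1-one | O=C(c1c(O)c(CN(C)C)c(O)c2C=CC(C)(C)Oc12)[C@@H](C)CC | intermediate
20 | 3-pentanone | CCC(=O)CC | starting material
21 | (Z)-trimethyl(pent-2-en-3-yloxy)silane (main isomer) | C/C=C(\O[Si](C)(C)C)CC | intermediate
22 | malonyl dichloride | ClC(=O)CC(=O)Cl | starting material
23 | 4-methyl-3,5-dioxoheptanoyl chloride (racemic, enolisable) | CCC(=O)C(C)C(=O)CC(=O)Cl | intermediate
24 | 6-ethyl-4-hydroxy-5-methyl-2H-pyran-2-one | CCc1oc(=O)cc(O)c1C | intermediate
25 | 7-hydroxy-2,2-dimethyl-8-[(2S)-2-methylbutanoyl]-6-methylidene-2H-chromen-5(6H)-one (one tautomer of the ortho-quinone methide) | C=C1C(=O)C2=C(OC(C)(C)C=C2)C(C(=O)[C@@H](C)CC)=C1O | intermediate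
26 | 3-({5,7-dihydroxy-2,2-dimethyl-8-[(2S)-2-methylbutanoyl]-2H-chromen-6-yl}methyl)-6-ethyl-4-hydroxy-5-methyl-2H-pyran-2-one | CCc1oc(=O)c(Cc2c(O)c3c(c(C(=O)[C@@H](C)CC)c2O)OC(C)(C)C=C3)c(O)c1C | target

## Step count and least certain steps

Total step count: 11. Longest linear sequence: 8 steps (1, 2, 3, 4, 5, 7, 8, 11); steps 6, 9 and 10 prepare the two side fragments.

Step 3 (key step). The most likely failure is conjugate delivery of a methyl group to C4, either of 5 or of the enone stage, or enolisation of the methyl ketone stage that stops the second addition. Both arise because the open-chain intermediate is a deactivated, enolisable enone. Premature ether closure during the quench would be harmless, since it leads to 9. The fallback sets out from 2 and comes back at 9. Wittig olefination of 2 with 1-(triphenylphosphoranylidene)propan-2-one should give (E)-4-[2-hydroxy-4,6-bis(methoxymethoxy)phenyl]but-3-en-2-one F1. A single 1,2-addition of methyllithium in the presence of CeCl3 (one extra equivalent for the free phenol) should then give 2-[(E)-3-hydroxy-3-methylbut-1-en-1-yl]-3,5-bis(methoxymethoxy)phenol F2. Warming F2 with the pyridinium acid of step 4 should ionise the carbinol to the aryl-stabilised allyl cation, in which the former alkene bond has lost much of its double-bond character, so that rotation and closure to 9 become possible. This replaces the double addition to a lactone by two separate single additions on an open chain.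

Step 5. The risk is loss of regiocontrol in the metalation, that is partial lithiation at C8, because the pyran oxygen together with the C7 MOM ether can also hold the base. The fallback sets out from 8 and comes back at 12. Treating 8 with three equivalents of n-BuLi should first form the phenoxide and the alkoxide. The position next to the phenoxide is then strongly deactivated, so the third equivalent should metalate only between the two MOM ethers. Capture with 10 should give 4-[(dimethylamino)methyl]-2-[(Z)-3-hydroxy-3-methylbut-1-en-1-yl]-3,5-bis(methoxymethoxy)phenol F3, and cyclodehydration with slightly more than one equivalent of camphorsulfonic acid in CH2Cl2 (the amine consumes one) should close the ether to 12.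

Step 7. The risk is proton transfer from the α-carbon of 15 to the hindered aryllithium 16 instead of carbonyl addition. This would return 12 and erode the configuration of unreacted amide and of the product. The fallback sets out from 12 and 15 and comes back at 18. Reduction of 15 with LiAlH4 at −78 °C should give (S)-2-methylbutanal F4, to be used at once. Addition of 16 (made from 12 as in step 7) to this far more electrophilic carbonyl at −78 °C should give (2S)-1-{6-[(dimethylamino)methyl]-5,7-bis(methoxymethoxy)-2,2-dimethyl-2H-chromen-8-yl}-2-methylbutan-1-ol F5 as a mixture at the carbinol carbon. Oxidation with Dess–Martin periodinane buffered with NaHCO3 should converge both epimers on 18.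

Step 11. The risk is slow extrusion of the amine, so that prolonged heating allows self-condensation of the quinone methide, transfer of the methylene unit to a second pyrone, or amine-mediated erosion at the stereocentre. The fallback sets out from 18 and comes back at 26. N-methylation of 18 with iodomethane in MeCN should give 1-{5,7-bis(methoxymethoxy)-2,2-dimethyl-8-[(2S)-2-methylbutanoyl]-2H-chromen-6-yl}-N,N,N-trimethylmethanaminium iodide F6. Acetal cleavage as in step 8 should give 1-{5,7-dihydroxy-2,2-dimethyl-8-[(2S)-2-methylbutanoyl]-2H-chromen-6-yl}-N,N,N-trimethylmethanaminium iodide F7. Exposure of F7 to 24 and NaHCO3 in aqueous MeCN at room temperature should release the quinone methide by loss of trimethylamine and give 26 without heating.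

## Further compounds

F1 | step 3 | (E)-4-[2-hydroxy-4,6-bis(methoxymethoxy)phenyl]but-3-en-2-one | CC(=O)/C=C/c1c(O)cc(OCOC)cc1OCOC
F2 | step 3 | 2-[(E)-3-hydroxy-3-methylbut-1-en-1-yl]-3,5-bis(methoxymethoxy)phenol | CC(C)(O)/C=C/c1c(O)cc(OCOC)cc1OCOC
F3 | step 5 | 4-[(dimethylamino)methyl]-2-[(Z)-3-hydroxy-3-methylbut-1-en-1-yl]-3,5-bis(methoxymethoxy)phenol | CC(C)(O)/C=C\c1c(O)cc(OCOC)c(CN(C)C)c1OCOC
F4 | step 7 | (S)-2-methylbutanal | O=C[C@@H](C)CC
F5 | step 7 | (2S)-1-{6-[(dimethylamino)methyl]-5,7-bis(methoxymethoxy)-2,2-dimethyl-2H-chromen-8-yl}-2-methylbutan-1-ol (both C1 epimers) | OC(c1c(OCOC)c(CN(C)C)c(OCOC)c2C=CC(C)(C)Oc12)[C@@H](C)CC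
F6 | step 11 | 1-{5,7-bis(methoxymethoxy)-2,2-dimethyl-8-[(2S)-2-methylbutanoyl]-2H-chromen-6-yl}-N,N,N-trimethylmethanaminium iodide | C[N+](C)(C)Cc1c(OCOC)c(C(=O)[C@@H](C)CC)c2OC(C)(C)C=Cc2c1OCOC.[I-]
F7 | step 11 | 1-{5,7-dihydroxy-2,2-dimethyl-8-[(2S)-2-methylbutanoyl]-2H-chromen-6-yl}-N,N,N-trimethylmethanaminium iodide | C[N+](C)(C)Cc1c(O)c(C(=O)[C@@H](C)CC)c2OC(C)(C)C=Cc2c1O.[I-]
A1 | alternative 1 | 1,1-dimethoxy-3-(trimethylsilyloxy)buta-1,3-diene | COC(OC)=CC(=C)O[Si](C)(C)C
A2 | alternative 1 | (S)-1-ethoxy-4-methylhex-1-yn-3-one | CCOC#CC(=O)[C@@H](C)CC
A3 | alternative 1 | (S)-1-(2-ethoxy-4-hydroxy-6-methoxyphenyl)-2-methylbutan-1-one | CCOc1cc(O)cc(OC)c1C(=O)[C@@H](C)CC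
A4 | alternative 1 | (S)-2-methyl-1-(2,4,6-trihydroxyphenyl)butan-1-one | O=C(c1c(O)cc(O)cc1O)[C@@H](C)CC
A5 | alternative 2 | methyl (2Z)-3-({3-[5,7-bis(methoxymethoxy)-2,2-dimethyl-2H-chromen-6-yl]propanoyl}oxy)-2-methylpent-2-enoate | CC/C(=C(\C)C(=O)OC)OC(=O)CCc1c(OCOC)cc2OC(C)(C)C=Cc2c1OCOC
A6 | alternative 2 | 3-{[5,7-bis(methoxymethoxy)-2,2-dimethyl-2H-chromen-6-yl]methyl}-6-ethyl-4-hydroxy-5-methyl-2H-pyran-2-one | CCc1oc(=O)c(Cc2c(OCOC)cc3OC(C)(C)C=Cc3c2OCOC)c(O)c1C
A7 | alternative 3 | ethyl 3-(1H-benzotriazol-1-yl)-2-{[4-(benzyloxy)-2,6-bis(methoxymethoxy)phenyl]methyl}-3-oxopropanoate (racemic) | CCOC(=O)C(Cc1c(OCOC)cc(OCc2ccccc2)cc1OCOC)C(=O)n1nnc2ccccc12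
A8 | alternative 3 | 3-{[4-(benzyloxy)-2,6-bis(methoxymethoxy)phenyl]methyl}-6-ethyl-4-hydroxy-5-methyl-2H-pyran-2-one | CCc1oc(=O)c(Cc2c(OCOC)cc(OCc3ccccc3)cc2OCOC)c(O)c1C
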